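The sesquiterpene half is traced back to commercial (−)-elemol, whose ring B already carries C5, C7 and C10 (eudesmane numbering) as in the target, with the C10 vinyl group (C1=C2) and the C5 isopropenyl group (C4=C3) trans-diequatorial. The route rests on stitching this 1,5-diene into ring A: a palladium-induced cyclization joins C2 to C3 and water caps the C4 cation, so one operation closes the trans-decalin and installs the 4α-oxygenated quaternary centre. Its precursor is elemol protected at O11 as the tert-butyldimethylsilyl ether. Hydrogenation, O-arylation of the C4 alkoxide with a dihaloaryl iodonium salt, two cross-couplings and fluoride desilylation then give the honokiol ether.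

Key step: step 2

Assumption: commercial (−)-elemol is taken to be the (1R,3S,4S) enantiomer, 2-[(1R,3S,4S)-4-ethenyl-4-methyl-3-(prop-1-en-2-yl)cyclohexyl]propan-2-ol. Eudesmane numbering and α/β descriptors (β = the face of the C10 methyl group) are used for the terpene part throughout, and TBS stands for tert-butyldimethylsilyl.

Step 1
Reactants: 1 (−)-elemol
Product: 2 elemol TBS ether (O11-silylated elema-1,3-diene; stereocentres as in 1)
Conditions: TBSOTf, 2,6-lutidine, CH2Cl2, 0 °C to rt
Reagents that add atoms: tert-butyldimethylsilyl trifluoromethanesulfonate, CC(C)(C)[Si](C)(C)OS(=O)(=O)C(F)(F)F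
Why: Silylation of a tertiary alcohol with a silyl triflate and a hindered pyridine base is reliable and leaves the diene alone; the TBS group is chosen over smaller trialkylsilyl groups because PdCl2(MeCN)2 in wet acetone, the medium of step 2, is itself able to cleave labile silyl ethers, whereas a tertiary TBS ether should persist there and through the basic steps that follow.

Step 2
Reactants: 2 elemol TBS ether
Product: 4 11-(tert-butyldimethylsilyloxy)eudesm-1-en-4α-ol (trans-fused; 4α-OH, 4β-CH3, 5α-H, 7β-side chain, 10β-CH3), via C1-palladated eudesman-4α-ol 3 (not isolated)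
Conditions: PdCl2(MeCN)2 (10 mol%), 1,4-benzoquinone (1.5 equiv), acetone/H2O 10:1, rt
Reagents that add atoms: water, O
Why: Proposed new method: divalent palladium binds the unhindered C1=C2 vinyl group and the C3 methylene of the isopropenyl group attacks C2 anti to the metal, forming the C2–C3 bond and leaving a tertiary cation at C4 and a σ-bond from C1 to palladium; water adds to C4 to give 3, and β-hydride elimination towards C2 (C10 is quaternary) releases the C1=C2 alkene of 4 and zerovalent palladium, which benzoquinone reoxidizes. The closest known reaction type is the PdCl2-catalysed Cope rearrangement of 2-substituted hexa-1,5-dienes, which runs through the same palladated cyclohexyl cation; there the cation fragments to the rearranged diene, whereas here fragmentation would give a strained (E,E)-cyclodeca-1,5-diene that lies uphill from the divinylcyclohexane, so capture by water should win. Ring A closes in the 6-endo mode through a chair in which both alkene arms stay equatorial on ring B, so the trans ring fusion follows from the existing C5 and C10 centres. The one new stereocentre, C4, is set by the axial C10 methyl group, which blocks the β face of the planar cation and sends water to the equatorial α face (4α-OH, 4β-CH3). The step needs cyclization to outrun Wacker-type hydroxypalladation of the vinyl group and water capture to outrun proton loss from the C4 cation; the neopentyl position of the vinyl group on quaternary C10, the enforced proximity of the two alkenes and the large excess of water are counted on for this.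

Step 3
Reactants: 4 11-(tert-butyldimethylsilyloxy)eudesm-1-en-4α-ol
Product: 5 11-(tert-butyldimethylsilyloxy)eudesman-4α-ol (cryptomeridiol 11-TBS ether)
Conditions: H2 (1 atm), 10% Pd/C, EtOAc, rt
Reagents that add atoms: none
Why: Heterogeneous catalytic hydrogenation of a cis-disubstituted ring alkene forms no stereocentre, and the homoallylic tertiary alcohol and the silyl ether are inert to it.

Step 4
Reactants: 6 2-bromo-4-chloro-1-iodobenzene
Product: 8 (2-bromo-4-chlorophenyl)(2,4,6-trimethoxyphenyl)iodonium tosylate, via hydroxy(tosyloxy)iodoarene 7 (not isolated)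
Conditions: mCPBA, TsOH·H2O, MeCN, 77 °C; then 1,3,5-trimethoxybenzene, 77 °C; precipitation with Et2O
Reagents that add atoms: p-toluenesulfonic acid, Cc1ccc(cc1)S(=O)(=O)O; 1,3,5-trimethoxybenzene, COc1cc(OC)cc(OC)c1
Why: One-pot synthesis of an unsymmetrical diaryliodonium salt, in which mCPBA and TsOH oxidize the aryl iodide to the trivalent iodine species 7 and this undergoes electrophilic aromatic substitution on the strongly nucleophilic 1,3,5-trimethoxybenzene.

Step 5
Reactants: 5 11-(tert-butyldimethylsilyloxy)eudesman-4α-ol and 8 (2-bromo-4-chlorophenyl)(2,4,6-trimethoxyphenyl)iodonium tosylate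
Product: 10 4α-(2-bromo-4-chlorophenoxy)-11-(tert-butyldimethylsilyloxy)eudesmane, via sodium alkoxide 9 (not isolated)
Conditions: NaH (1.2 equiv), TBME, rt; then 8, rt to 50 °C
Reagents that add atoms: none
Why: Metal-free O-arylation of an alkoxide with a diaryliodonium salt (ligand coupling at trivalent iodine), a reaction established for tertiary alkoxides, should transfer the electron-poor, ortho-substituted 2-bromo-4-chlorophenyl ligand in preference to the electron-rich trimethoxyphenyl dummy, and because the new bond is made at oxygen the C4 configuration set in step 2 is untouched.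

Step 6
Reactants: 11 4-bromophenol
Product: 12 1-(allyloxy)-4-bromobenzene
Conditions: allyl bromide, K2CO3, acetone, reflux
Reagents that add atoms: allyl bromide, C=CCBr
Why: Williamson ether synthesis of a phenoxide with a reactive allylic bromide.

Step 7
Reactants: 12 1-(allyloxy)-4-bromobenzene
Product: 13 2-allyl-4-bromophenol
Conditions: N,N-diethylaniline, 200 °C
Reagents that add atoms: none
Why: Aromatic Claisen rearrangement ([3,3]-sigmatropic shift followed by tautomerization) delivers the allyl group to the free ortho position, the para position being blocked by bromine.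

Step 8
Reactants: 13 2-allyl-4-bromophenol
Product: 14 2-allyl-4-(4,4,5,5-tetramethyl-1,3,2-dioxaborolan-2-yl)phenol
Conditions: B2pin2, Pd(dppf)Cl2 (3 mol%), KOAc, 1,4-dioxane, 85 °C
Reagents that add atoms: bis(pinacolato)diboron, CC1(C)OB(OC1(C)C)B1OC(C)(C)C(C)(C)O1
Why: Miyaura borylation of the aryl bromide, in which KOAc is too weak a base to trigger Suzuki homocoupling and the free phenol and the allyl group are tolerated.

Step 9
Reactants: 10 4α-(2-bromo-4-chlorophenoxy)-11-(tert-butyldimethylsilyloxy)eudesmane and 14 2-allyl-4-(4,4,5,5-tetramethyl-1,3,2-dioxaborolan-2-yl)phenol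
Product: 15 4α-[(3′-allyl-5-chloro-4′-hydroxy-[1,1′-biphenyl]-2-yl)oxy]-11-(tert-butyldimethylsilyloxy)eudesmane
Conditions: Pd(dppf)Cl2 (5 mol%), K2CO3, 1,4-dioxane/H2O 4:1 (degassed), 85 °C
Reagents that add atoms: none
Why: Suzuki–Miyaura coupling in which oxidative addition of zerovalent palladium bearing dppf occurs at the C–Br bond and leaves the para C–Cl bond, the tert-alkyl aryl ether, the silyl ether, the free phenol and the allyl group alone.

Step 10
Reactants: 15 4α-[(3′-allyl-5-chloro-4′-hydroxy-[1,1′-biphenyl]-2-yl)oxy]-11-(tert-butyldimethylsilyloxy)eudesmane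
Product: 16 4α-[(3′,5-diallyl-4′-hydroxy-[1,1′-biphenyl]-2-yl)oxy]-11-(tert-butyldimethylsilyloxy)eudesmane
Conditions: allylboronic acid pinacol ester, Pd2(dba)3 (2.5 mol%), XPhos (10 mol%), K3PO4, THF/H2O 10:1, 65 °C
Reagents that add atoms: allylboronic acid pinacol ester, C=CCB1OC(C)(C)C(C)(C)O1
Why: Suzuki–Miyaura allylation of an aryl chloride, for which the bulky electron-rich biarylphosphine XPhos brings about oxidative addition at the electron-rich C–Cl bond, while the unsubstituted allyl group poses no regiochemical question and the moderate temperature limits migration of the double bond.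

Step 11
Reactants: 16 4α-[(3′,5-diallyl-4′-hydroxy-[1,1′-biphenyl]-2-yl)oxy]-11-(tert-butyldimethylsilyloxy)eudesmane
Product: 17 4α-[(3′,5-diallyl-4′-hydroxy-[1,1′-biphenyl]-2-yl)oxy]eudesman-11-ol (the target, honokiol etherified at O2 by C4 of the eudesmane)
Conditions: TBAF (excess), THF, 60 °C; aq. NH4Cl
Reagents that add atoms: none
Why: Fluoride-mediated cleavage of the Si–O bond, driven by the strong Si–F bond, frees the tertiary C11 alcohol under basic conditions, which are preferred to acid because the tert-alkyl aryl ether at C4 could ionize under acid.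

Compound list

1 | (−)-elemol, 2-[(1R,3S,4S)-4-ethenyl-4-methyl-3-(prop-1-en-2-yl)cyclohexyl]propan-2-ol | C=C[C@]1(C)CC[C@@H](C(C)(C)O)C[C@H]1C(C)=C | starting material
2 | elemol tert-butyldimethylsilyl ether | C=C[C@]1(C)CC[C@@H](C(C)(C)O[Si](C)(C)C(C)(C)C)C[C@H]1C(C)=C | intermediate
3 | 1β-(chloropalladio)-11-(tert-butyldimethylsilyloxy)eudesman-4α-ol (σ-alkylpalladium chloride, further ligands omitted) | O[C@]1(C)CC[C@@H]([Pd]Cl)[C@]2(C)CC[C@@H](C(C)(C)O[Si](C)(C)C(C)(C)C)C[C@H]21 | intermediate
4 | 11-(tert-butyldimethylsilyloxy)eudesm-1-en-4α-ol | O[C@]1(C)CC=C[C@]2(C)CC[C@@H](C(C)(C)O[Si](C)(C)C(C)(C)C)C[C@H]21 | intermediate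
5 | 11-(tert-butyldimethylsilyloxy)eudesman-4α-ol | O[C@]1(C)CCC[C@]2(C)CC[C@@H](C(C)(C)O[Si](C)(C)C(C)(C)C)C[C@H]21 | intermediate
6 | 2-bromo-4-chloro-1-iodobenzene | Clc1ccc(I)c(Br)c1 | starting material
7 | 2-bromo-4-chloro-1-[hydroxy(tosyloxy)iodo]benzene | Cc1ccc(cc1)S(=O)(=O)OI(O)c1ccc(Cl)cc1Br | intermediate
8 | (2-bromo-4-chlorophenyl)(2,4,6-trimethoxyphenyl)iodonium tosylate | COc1cc(OC)c([I+]c2ccc(Cl)cc2Br)c(OC)c1.Cc1ccc(cc1)S(=O)(=O)[O-] | intermediate
9 | sodium 11-(tert-butyldimethylsilyloxy)eudesman-4α-olate | [Na+].[O-][C@]1(C)CCC[C@]2(C)CC[C@@H](C(C)(C)O[Si](C)(C)C(C)(C)C)C[C@H]21 | intermediate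
10 | 4α-(2-bromo-4-chlorophenoxy)-11-(tert-butyldimethylsilyloxy)eudesmane | Clc1ccc(O[C@]2(C)CCC[C@]3(C)CC[C@@H](C(C)(C)O[Si](C)(C)C(C)(C)C)C[C@H]32)c(Br)c1 | intermediate
11 | 4-bromophenol | Oc1ccc(Br)cc1 | starting material
12 | 1-(allyloxy)-4-bromobenzene | C=CCOc1ccc(Br)cc1 | intermediate
13 | 2-allyl-4-bromophenol | C=CCc1cc(Br)ccc1O | intermediate
14 | 2-allyl-4-(4,4,5,5-tetramethyl-1,3,2-dioxaborolan-2-yl)phenol | C=CCc1cc(B2OC(C)(C)C(C)(C)O2)ccc1O | intermediate
15 | 4α-[(3′-allyl-5-chloro-4′-hydroxy-[1,1′-biphenyl]-2-yl)oxy]-11-(tert-butyldimethylsilyloxy)eudesmane | Clc1ccc(O[C@]2(C)CCC[C@]3(C)CC[C@@H](C(C)(C)O[Si](C)(C)C(C)(C)C)C[C@H]32)c(-c2ccc(O)c(CC=C)c2)c1 | intermediate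
16 | 4α-[(3′,5-diallyl-4′-hydroxy-[1,1′-biphenyl]-2-yl)oxy]-11-(tert-butyldimethylsilyloxy)eudesmane | C=CCc1ccc(O[C@]2(C)CCC[C@]3(C)CC[C@@H](C(C)(C)O[Si](C)(C)C(C)(C)C)C[C@H]32)c(-c2ccc(O)c(CC=C)c2)c1 | intermediate
17 | 4α-[(3′,5-diallyl-4′-hydroxy-[1,1′-biphenyl]-2-yl)oxy]eudesman-11-ol (CNP0219722.1) | C=CCc1ccc(O[C@]2(C)CCC[C@]3(C)CC[C@@H](C(C)(C)O)C[C@H]32)c(-c2ccc(O)c(CC=C)c2)c1 | target

Total step count: 11. Longest linear sequence: 7 steps (steps 1, 2, 3, 5, 9, 10 and 11, from elemol 1).

Steps most likely to fail

Step 2 (key step, new method). What may go wrong: Wacker-type hydroxypalladation of the vinyl group may outrun the cyclization, the C4 cation may lose a proton to ring or exocyclic alkenes before water arrives, or the catalyst may deposit as palladium black before turnover. The fallback uses known chemistry, sets out from 2 and returns at 4. The isopropenyl group, the more electron-rich of the two alkenes, is epoxidized selectively (Prilezhaev reaction; mCPBA, 1 equiv, NaHCO3, CH2Cl2, 0 °C) to the oxirane F1, formed as both epimers at the oxirane carbon, which is of no consequence. Periodic acid (H5IO6, THF/H2O, rt) cleaves it to the C4 methyl ketone F2. Allylmagnesium bromide (THF, −78 °C) should add under Felkin–Anh control, with quaternary C10 as the large group anti to the nucleophile, which places the hydroxyl in the 4α sense and gives the homoallylic alcohol F3. Ring-closing metathesis of the C10 vinyl group with the new allyl group, using the second-generation Grubbs catalyst RuCl2(=CHPh)(H2IMes)(PCy3) in CH2Cl2 at 40 °C, closes ring A with the C1=C2 double bond and gives 4.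

Step 5. What may go wrong: the hindered alkoxide may act as a base and deprotonate the iodonium salt next to iodine (aryne formation and loss of regiocontrol), or ligand coupling at the crowded oxygen may be too slow. The fallback sets out from 5 and returns at 10. The potassium alkoxide (KN(SiMe3)2, THF, 0 °C) undergoes nucleophilic aromatic substitution on 2-bromo-1-fluoro-4-nitrobenzene to give the 2-bromo-4-nitrophenyl ether F4. Reduction of the nitro group (Fe, NH4Cl, EtOH/H2O, 70 °C) gives the aniline F5. Sandmeyer chlorination under anhydrous conditions (t-BuONO, CuCl2, MeCN, 0 °C to rt) then gives 10.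

Step 10. What may go wrong: oxidative addition into the electron-rich C–Cl bond may be sluggish, and the allyl double bonds may migrate into conjugation through palladium hydride species at the temperature then needed. The fallback inverts the order of the two couplings so that the allyl group is attached at a C–Br bond before the phenol ring arrives. It sets out from 5 and returns at 16. 4-Bromo-2-chloro-1-iodobenzene is converted as in step 4 into (4-bromo-2-chlorophenyl)(2,4,6-trimethoxyphenyl)iodonium tosylate F6. This arylates the sodium alkoxide 9 of 5 under the conditions of step 5 to give the 4-bromo-2-chlorophenyl ether F7. Suzuki–Miyaura allylation at the para C–Br bond (allylboronic acid pinacol ester, Pd(dppf)Cl2, K2CO3, 1,4-dioxane/H2O, 70 °C) gives the 4-allyl-2-chlorophenyl ether F8. Suzuki–Miyaura coupling of its ortho C–Cl bond with 14 (Pd(OAc)2, SPhos, K3PO4, toluene/H2O, 90 °C) gives 16.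

Further compounds

F1 | step 2 | 3,4-epoxy-11-(tert-butyldimethylsilyloxy)elem-1-ene (oxirane of the isopropenyl group, both epimers at the oxirane carbon) | C=C[C@]1(C)CC[C@@H](C(C)(C)O[Si](C)(C)C(C)(C)C)C[C@H]1C2(C)CO2
F2 | step 2 | C4 methyl ketone, 1-[(1R,2S,5R)-configured 2-ethenyl-2-methyl-5-(2-TBS-oxypropan-2-yl)cyclohexyl]ethanone (stereocentres as in 2) | C=C[C@]1(C)CC[C@@H](C(C)(C)O[Si](C)(C)C(C)(C)C)C[C@H]1C(C)=O
F3 | step 2 | homoallylic tertiary alcohol from Felkin–Anh allylation of F2 (carbinol carbon configured as C4 of 4) | C=C[C@]1(C)CC[C@@H](C(C)(C)O[Si](C)(C)C(C)(C)C)C[C@H]1[C@](C)(O)CC=C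
F4 | step 5 | 4α-(2-bromo-4-nitrophenoxy)-11-(tert-butyldimethylsilyloxy)eudesmane | [O-][N+](=O)c1ccc(O[C@]2(C)CCC[C@]3(C)CC[C@@H](C(C)(C)O[Si](C)(C)C(C)(C)C)C[C@H]32)c(Br)c1
F5 | step 5 | 4α-(4-amino-2-bromophenoxy)-11-(tert-butyldimethylsilyloxy)eudesmane | Nc1ccc(O[C@]2(C)CCC[C@]3(C)CC[C@@H](C(C)(C)O[Si](C)(C)C(C)(C)C)C[C@H]32)c(Br)c1
F6 | step 10 | (4-bromo-2-chlorophenyl)(2,4,6-trimethoxyphenyl)iodonium tosylate | COc1cc(OC)c([I+]c2ccc(Br)cc2Cl)c(OC)c1.Cc1ccc(cc1)S(=O)(=O)[O-]
F7 | step 10 | 4α-(4-bromo-2-chlorophenoxy)-11-(tert-butyldimethylsilyloxy)eudesmane | Brc1ccc(O[C@]2(C)CCC[C@]3(C)CC[C@@H](C(C)(C)O[Si](C)(C)C(C)(C)C)C[C@H]32)c(Cl)c1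
F8 | step 10 | 4α-(4-allyl-2-chlorophenoxy)-11-(tert-butyldimethylsilyloxy)eudesmane | C=CCc1ccc(O[C@]2(C)CCC[C@]3(C)CC[C@@H](C(C)(C)O[Si](C)(C)C(C)(C)C)C[C@H]32)c(Cl)c1
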